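**Retrosynthetic overview**
- The target is reached last by Lewis-acid removal of an isopropyl group from 3-hexadecyl-2-isopropoxy-5-methoxy-1,4-benzoquinone; the methyl ether stays.
- The quinone ring (the only ring of the target) is not taken from an arene. It is made by thermal ring expansion of a 4-alkenyl-4-hydroxycyclobutenone: 4π ring opening, dienylketene, 6π ring closure, hydroquinone, quinone.
- That cyclobutenone comes from 3-hexadecyl-4-isopropoxycyclobutenedione and (Z)-2-methoxyvinyllithium, which adds at the carbonyl next to the isopropoxy-bearing carbon. This connectivity fixes the 2-OR / 3-alkyl / 5-OMe / 6-H pattern.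
- The cyclobutenedione comes from diisopropyl squarate and hexadecylmagnesium bromide; the vinyllithium comes from methyl vinyl ether.
- Ring order: the four-membered ring is bought (squarate); the six-membered ring is formed in step 5.

**Assumption:** the target has no stereocentre and no stereogenic double bond, so "single enantiomer" means the achiral compound as drawn; the side chain is n-hexadecyl (16 carbons).

**Step 1**
Reactants: 1 hexadecyl bromide (1-bromohexadecane); 2 diisopropyl squarate (3,4-diisopropoxycyclobut-3-ene-1,2-dione)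
Product: 5 rac-4-hexadecyl-4-hydroxy-2,3-diisopropoxycyclobut-2-en-1-one, via hexadecylmagnesium bromide 3 (not isolated), via bromomagnesium alkoxide 4 (not isolated)
Conditions: Mg turnings, THF, reflux; then added to 2, THF, −78 °C, 1 h; sat. aq NH4Cl
Reagents that add atoms: none
Why: Grignard formation followed by 1,2-addition to one squarate carbonyl at low temperature, where the tetrahedral alkoxide resists a second addition; the new stereocentre is racemic and is destroyed in step 2.

**Step 2**
Reactants: 5 rac-4-hexadecyl-4-hydroxy-2,3-diisopropoxycyclobut-2-en-1-one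
Product: 6 3-hexadecyl-4-isopropoxycyclobut-3-ene-1,2-dione
Conditions: 12 M aq HCl (cat.), CH2Cl2, rt, 1 h
Reagents that add atoms: water, O (oxygen of the new C=O; one water is also released from the carbinol, so the step is water-neutral)
Why: acid-catalysed 1,3-carbonyl transposition, in which ionisation of the tertiary carbinol and hydration at the alkoxy-stabilised terminus expel isopropanol and give the alkyl cyclobutenedione.

**Step 3**
Reactants: 7 methyl vinyl ether (methoxyethene)
Product: 9 (Z)-1-bromo-2-methoxyethene, via 1,2-dibromo-1-methoxyethane 8 (not isolated)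
Conditions: Br2, CH2Cl2, −78 °C; then PhNEt2, 90 °C; fractional distillation
Reagents that add atoms: bromine, BrBr
Why: electrophilic bromination of the enol ether, then amine-mediated dehydrobromination through the oxocarbenium ion, which loses the α-bromide and gives mainly the Z β-bromo enol ether.

**Step 4**
Reactants: 6 3-hexadecyl-4-isopropoxycyclobut-3-ene-1,2-dione; 9 (Z)-1-bromo-2-methoxyethene
Product: 12 rac-2-hexadecyl-4-hydroxy-3-isopropoxy-4-[(Z)-2-methoxyethenyl]cyclobut-2-en-1-one, via (Z)-2-methoxyvinyllithium 10 (not isolated), via lithium alkoxide 11 (not isolated)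
Conditions: 9 (1.5 equiv), n-BuLi (1.4 equiv), Et2O, −78 °C, 45 min; then 6 in THF, −78 °C, 30 min; sat. aq NH4Cl at −78 °C; crude product used at once
Reagents that add atoms: none
Why: lithium–bromine exchange with retention of the Z geometry, then 1,2-addition to the carbonyl next to the isopropoxy-bearing carbon, because the other carbonyl is deactivated as a vinylogous ester; the carbinol stereocentre is racemic and is lost in step 5.

**Step 5**
Reactants: 12 rac-2-hexadecyl-4-hydroxy-3-isopropoxy-4-[(Z)-2-methoxyethenyl]cyclobut-2-en-1-one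
Product: 16 3-hexadecyl-2-isopropoxy-5-methoxy-1,4-benzoquinone, via dienylketene 13 (not isolated), via cyclohexadienone 14 (not isolated), via hydroquinone 15 (not isolated)
Conditions: degassed p-xylene, base-washed flask, 138 °C, 45 min; cool; then Ag2O (1.5 equiv), rt, 30 min; filter
Reagents that add atoms: none
Why: Moore–Liebeskind ring expansion, in which conrotatory 4π opening (hydroxyl outward, alkenyl inward) gives a dienylketene that closes by 6π electrocyclisation and tautomerises to the hydroquinone, which Ag2O oxidises to the quinone with the substituent pattern fixed by connectivity.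

**Step 6**
Reactants: 16 3-hexadecyl-2-isopropoxy-5-methoxy-1,4-benzoquinone
Product: 18 3-hexadecyl-2-hydroxy-5-methoxy-1,4-benzoquinone (target), via dichloroboryl ether 17 (not isolated)
Conditions: BCl3 (1.2 equiv, 1 M in CH2Cl2), CH2Cl2, −78 → −20 °C; then H2O
Reagents that add atoms: none
Why: Lewis-acid dealkylation of a vinylogous ester, where BCl3 on the conjugated carbonyl makes the C2 oxygen oxocarbenium-like and the secondary isopropyl group is lost to chloride much faster than the methyl group; the C2 ether, twisted by the neighbouring chain, is also the intrinsically more labile one.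

**Compound list**
1 | hexadecyl bromide (1-bromohexadecane) | CCCCCCCCCCCCCCCCBr | starting material
2 | diisopropyl squarate (3,4-diisopropoxycyclobut-3-ene-1,2-dione) | CC(C)OC1=C(OC(C)C)C(=O)C1=O | starting material
3 | hexadecylmagnesium bromide | CCCCCCCCCCCCCCCC[Mg]Br | intermediate (not isolated)
4 | bromomagnesium 1-hexadecyl-2,3-diisopropoxy-4-oxocyclobut-2-en-1-olate (racemic) | CCCCCCCCCCCCCCCCC1(O[Mg]Br)C(OC(C)C)=C(OC(C)C)C1=O | intermediate (not isolated)
5 | rac-4-hexadecyl-4-hydroxy-2,3-diisopropoxycyclobut-2-en-1-one | CCCCCCCCCCCCCCCCC1(O)C(OC(C)C)=C(OC(C)C)C1=O | intermediate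
6 | 3-hexadecyl-4-isopropoxycyclobut-3-ene-1,2-dione | CCCCCCCCCCCCCCCCC1=C(OC(C)C)C(=O)C1=O | intermediate
7 | methyl vinyl ether (methoxyethene) | COC=C | starting material
8 | 1,2-dibromo-1-methoxyethane (racemic) | COC(Br)CBr | intermediate (not isolated)
9 | (Z)-1-bromo-2-methoxyethene | CO/C=C\Br | intermediate
10 | (Z)-2-methoxyvinyllithium | CO/C=C\[Li] | intermediate (not isolated)
11 | lithium 3-hexadecyl-2-isopropoxy-1-[(Z)-2-methoxyethenyl]-4-oxocyclobut-2-en-1-olate (racemic) | CCCCCCCCCCCCCCCCC1=C(OC(C)C)C(O[Li])(/C=C\OC)C1=O | intermediate (not isolated)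
12 | rac-2-hexadecyl-4-hydroxy-3-isopropoxy-4-[(Z)-2-methoxyethenyl]cyclobut-2-en-1-one | CCCCCCCCCCCCCCCCC1=C(OC(C)C)C(O)(/C=C\OC)C1=O | intermediate
13 | (3Z,5Z)-2-hexadecyl-4-hydroxy-3-isopropoxy-6-methoxyhexa-1,3,5-trien-1-one (dienylketene) | CCCCCCCCCCCCCCCCC(=C=O)/C(OC(C)C)=C(O)\C=C/OC | intermediate (not isolated)
14 | 2-hexadecyl-4-hydroxy-3-isopropoxy-6-methoxycyclohexa-2,4-dien-1-one (racemic) | CCCCCCCCCCCCCCCCC1=C(OC(C)C)C(O)=CC(OC)C1=O | intermediate (not isolated)
15 | 3-hexadecyl-2-isopropoxy-5-methoxybenzene-1,4-diol | CCCCCCCCCCCCCCCCc1c(O)c(OC)cc(O)c1OC(C)C | intermediate (not isolated)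
16 | 3-hexadecyl-2-isopropoxy-5-methoxy-1,4-benzoquinone | CCCCCCCCCCCCCCCCC1=C(OC(C)C)C(=O)C=C(OC)C1=O | intermediate
17 | 2-(dichloroboryloxy)-3-hexadecyl-5-methoxy-1,4-benzoquinone | CCCCCCCCCCCCCCCCC1=C(OB(Cl)Cl)C(=O)C=C(OC)C1=O | intermediate (not isolated)
18 | 3-hexadecyl-2-hydroxy-5-methoxy-1,4-benzoquinone | CCCCCCCCCCCCCCCCC1=C(O)C(=O)C=C(OC)C1=O | target

**Step count and risks**
Total steps: 6. Longest linear sequence: 5 (steps 1, 2, 4, 5, 6); step 3 is a one-step side branch.

The three steps most likely to fail:

Step 4. The vinyllithium 10 can lose LiOMe before it adds, and the product 12 is an acid-sensitive β-methoxy allylic alcohol. The fallback brings in the two carbons as an alkyne and makes the Z-alkene afterwards. It sets out from 6. Methoxyethyne F1, distilled from 2-chloro-1,1-dimethoxyethane after treatment with NaNH2 in liquid NH3, is lithiated with n-BuLi at −78 °C to lithium methoxyacetylide F2. F2 adds to the same carbonyl of 6 and gives rac-2-hexadecyl-4-hydroxy-3-isopropoxy-4-(methoxyethynyl)cyclobut-2-en-1-one F3. Cis-semihydrogenation of F3 (H2, Pd on CaCO3 poisoned with Pb(OAc)2, quinoline, EtOAc) comes back to the route at 12. F3 itself is not heated, because an alkoxy group on the alkyne is expected to steer the ketene toward five-membered ring closure.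

Step 5. The thermolysis of 12 may be spoiled by allylic transposition of the enol ether carbinol before ring opening. The fallback expands the ring through the alkynyl (Moore) manifold and adds the methoxy group afterwards. It sets out from 6. Ethynylmagnesium bromide (THF, −78 °C) gives rac-4-ethynyl-2-hexadecyl-4-hydroxy-3-isopropoxycyclobut-2-en-1-one F4. Heating F4 in p-xylene at 138 °C gives 2-hexadecyl-3-isopropoxy-1,4-benzoquinone F5 directly by Moore rearrangement. MeOH with ZnCl2 under O2 then adds methanol at C5, the position β to the more electrophilic carbonyl. This gives hydroquinone 15, where the route is rejoined, and 15 is oxidised to 16 as in step 5.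

Step 6. BCl3 may also cleave the methyl ether or give a mixture. The fallback removes both alkyl groups and puts the methyl back selectively. It sets out from 16. Hydrolysis of both vinylogous esters (2 M aq NaOH, EtOH, 60 °C; then HCl) gives 3-hexadecyl-2,5-dihydroxy-1,4-benzoquinone F6. Vinylogous Fischer esterification (MeOH, cat. H2SO4, rt, stopped at the mono-ether) then methylates only the unhindered C5 hydroxyl, because the C2 hydroxyl is shielded by the chain. This comes back to the route at 18.

**Further compounds**
F1 | step 4 | methoxyethyne | COC#C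
F2 | step 4 | lithium methoxyacetylide | COC#C[Li]
F3 | step 4 | rac-2-hexadecyl-4-hydroxy-3-isopropoxy-4-(methoxyethynyl)cyclobut-2-en-1-one | CCCCCCCCCCCCCCCCC1=C(OC(C)C)C(O)(C#COC)C1=O
F4 | step 5 | rac-4-ethynyl-2-hexadecyl-4-hydroxy-3-isopropoxycyclobut-2-en-1-one | CCCCCCCCCCCCCCCCC1=C(OC(C)C)C(O)(C#C)C1=O
F5 | step 5 | 2-hexadecyl-3-isopropoxy-1,4-benzoquinone | CCCCCCCCCCCCCCCCC1=C(OC(C)C)C(=O)C=CC1=O
F6 | step 6 | 3-hexadecyl-2,5-dihydroxy-1,4-benzoquinone | CCCCCCCCCCCCCCCCC1=C(O)C(=O)C=C(O)C1=O
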